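**Retrosynthetic overview**
- The target comes from one reductive global deprotection of a flavone that carries three benzyl ethers and the 3′-sulfate masked as its 2,2,2-trichloroethyl diester.
- Key disconnection C2–C1′: a C2-zincated 5,7-bis(benzyloxy)chromone (C2 used as a nucleophile, a masked acyl anion) is joined to a ring B aryl iodide that already carries the masked sulfate.
- Ring B partner: 2-(benzyloxy)phenol is converted to the trichloroethyl sulfate, then iodinated para to the benzyloxy group.
- Chromone: phloroacetophenone is bis-benzylated, then taken through an enaminone to the C2-unsubstituted chromone.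
- Ring order: ring A is bought, ring C is closed on it in step 2, and ring B is attached last in step 5.

Assumption: the target has no stereocentre, so the structure as drawn is its only stereoisomer. The free sulfuric acid monoester is obtained by cold acidification of its ammonium salt.

**Step 1**
Reactants: 1 2′,4′,6′-trihydroxyacetophenone
Product: 2 phloroacetophenone 2′,4′-di-O-benzyl ether (1-[2,4-bis(benzyloxy)-6-hydroxyphenyl]ethan-1-one)
Conditions: BnBr (2.1 equiv), K2CO3 (2.2 equiv), DMF, 0 °C → rt
Reagents that add atoms: benzyl bromide, BrCc1ccccc1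
Why: Williamson etherification takes the 4-OH and one ortho OH, while the remaining ortho OH is locked in a hydrogen bond to the ketone and is the least nucleophilic, so alkylation stops at the bis-ether.

**Step 2**
Reactants: 2 phloroacetophenone 2′,4′-di-O-benzyl ether
Product: 4 chromone 5,7-bis(benzyloxy)-4H-chromen-4-one, via enaminone 3 (not isolated)
Conditions: Me2NCH(OMe)2 (3 equiv), toluene, 100 °C; evaporate; AcOH, 100 °C
Reagents that add atoms: N,N-dimethylformamide dimethyl acetal, COC(OC)N(C)C
Why: Condensation of the methyl ketone with the amide acetal gives the enaminone, and acid-promoted intramolecular conjugate addition–elimination of dimethylamine (enaminone chromone synthesis) closes ring C with C2 left as C–H.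

**Step 3**
Reactants: 5 2-(benzyloxy)phenol
Product: 6 aryl sulfate diester 2-(benzyloxy)phenyl 2,2,2-trichloroethyl sulfate
Conditions: Cl3CCH2OSO2Cl (1.2 equiv), Et3N (1.5 equiv), DMAP (cat.), THF, 0 °C → rt
Reagents that add atoms: 2,2,2-trichloroethyl chlorosulfate, ClS(=O)(=O)OCC(Cl)(Cl)Cl
Why: DMAP-catalysed O-sulfonylation (sulfuryl transfer) of the phenol installs the sulfate as a neutral, acid-stable diester that can be carried through the following steps.

**Step 4**
Reactants: 6 2-(benzyloxy)phenyl 2,2,2-trichloroethyl sulfate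
Product: 7 aryl iodide 2-(benzyloxy)-5-iodophenyl 2,2,2-trichloroethyl sulfate
Conditions: NIS (1.1 equiv), TFA, MeCN, rt
Reagents that add atoms: N-iodosuccinimide, O=C1CCC(=O)N1I
Why: Electrophilic aromatic iodination goes para to the benzyloxy group, the only strong donor (the sulfate-bearing oxygen is deactivated), and this carbon is the future C1′.

**Step 5**
Reactants: 4 5,7-bis(benzyloxy)-4H-chromen-4-one; 7 2-(benzyloxy)-5-iodophenyl 2,2,2-trichloroethyl sulfate
Product: 9 protected flavone 2-(benzyloxy)-5-[5,7-bis(benzyloxy)-4-oxo-4H-chromen-2-yl]phenyl 2,2,2-trichloroethyl sulfate, via chromon-2-ylzinc chloride 8 (not isolated)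
Conditions: TMPZnCl·LiCl (1.3 equiv; TMP = 2,2,6,6-tetramethylpiperidide), THF, 25 °C, 1 h; then 7 (0.85 equiv), Pd(dba)2 (3 mol %), tri(2-furyl)phosphine (6 mol %), THF, 25 → 50 °C
Reagents that add atoms: none
Why: Deprotonative zincation removes the most acidic chromone proton, C2–H next to the ring oxygen (no carbonyl-bound magnesium is present to steer the base to C3), which turns the normally electrophilic C2 into a nucleophilic α-oxyvinyl zinc species, a masked acyl anion, and Negishi cross-coupling under zerovalent palladium joins it to the electrophilic aryl iodide carbon; no stereocentre is formed.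

**Step 6**
Reactants: 9 2-(benzyloxy)-5-[5,7-bis(benzyloxy)-4-oxo-4H-chromen-2-yl]phenyl 2,2,2-trichloroethyl sulfate
Product: 11 luteolin 3′-sulfate, via ammonium luteolin 3′-sulfate 10 (not isolated)
Conditions: 10 % Pd/C, HCO2NH4 (12 equiv), MeOH–THF 1:1, 25 °C, stop at full conversion; filter; 1 M HCl to pH 2, 0 °C, C18 desalting, lyophilise
Reagents that add atoms: none
Why: Catalytic transfer hydrogenolysis cleaves the three aryl benzyl ethers and reductively fragments the trichloroethyl ester (loss of chloride and 1,1-dichloroethene), leaving the inert aryl sulfate monoester as its ammonium salt, which cold acid protonates; the free acid is hydrolytically labile and is best stored as the salt.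

**Compound list**
1 | 2′,4′,6′-trihydroxyacetophenone | CC(=O)c1c(O)cc(O)cc1O | starting material
2 | 1-[2,4-bis(benzyloxy)-6-hydroxyphenyl]ethan-1-one | CC(=O)c1c(O)cc(OCc2ccccc2)cc1OCc1ccccc1 | intermediate
3 | (E)-1-[2,4-bis(benzyloxy)-6-hydroxyphenyl]-3-(dimethylamino)prop-2-en-1-one | CN(C)/C=C/C(=O)c1c(O)cc(OCc2ccccc2)cc1OCc1ccccc1 | intermediate
4 | 5,7-bis(benzyloxy)-4H-chromen-4-one | O=c1ccoc2cc(OCc3ccccc3)cc(OCc3ccccc3)c12 | intermediate
5 | 2-(benzyloxy)phenol | Oc1ccccc1OCc1ccccc1 | starting material
6 | 2-(benzyloxy)phenyl 2,2,2-trichloroethyl sulfate | ClC(Cl)(Cl)COS(=O)(=O)Oc1ccccc1OCc1ccccc1 | intermediate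
7 | 2-(benzyloxy)-5-iodophenyl 2,2,2-trichloroethyl sulfate | ClC(Cl)(Cl)COS(=O)(=O)Oc1cc(I)ccc1OCc1ccccc1 | intermediate
8 | [5,7-bis(benzyloxy)-4-oxo-4H-chromen-2-yl]zinc chloride (lithium chloride complex) | Cl[Zn]c1cc(=O)c2c(OCc3ccccc3)cc(OCc3ccccc3)cc2o1 | intermediate
9 | 2-(benzyloxy)-5-[5,7-bis(benzyloxy)-4-oxo-4H-chromen-2-yl]phenyl 2,2,2-trichloroethyl sulfate | O=c1cc(-c2ccc(OCc3ccccc3)c(OS(=O)(=O)OCC(Cl)(Cl)Cl)c2)oc2cc(OCc3ccccc3)cc(OCc3ccccc3)c12 | intermediate
10 | ammonium luteolin 3′-sulfate | [NH4+].O=c1cc(-c2ccc(O)c(OS(=O)(=O)[O-])c2)oc2cc(O)cc(O)c12 | intermediate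
11 | luteolin 3′-sulfate | O=c1cc(-c2ccc(O)c(OS(=O)(=O)O)c2)oc2cc(O)cc(O)c12 | target

**Totals**
Total step count: 6. Longest linear sequence: 4 steps (1 → 2 → 4 → 9 → 11, or 5 → 6 → 7 → 9 → 11).

**Steps most likely to fail**

Step 5 (zincation and Negishi coupling). The main risk is that the trichloroethyl sulfate diester does not survive the zinc amide or the zerovalent palladium catalyst, or that it slows the coupling. The fallback carries the 3′-oxygen through the coupling as an acetate and sulfates afterwards. It sets out from 5 and comes back to the route at 9. Phenol 5 is acetylated (Ac2O, pyridine) to 2-(benzyloxy)phenyl acetate F1. This is iodinated para to the benzyloxy group (NIS, TFA, MeCN) to 2-(benzyloxy)-5-iodophenyl acetate F2. F2 is coupled with zinc reagent 8 under the step 5 catalyst to give 2-(benzyloxy)-5-[5,7-bis(benzyloxy)-4-oxo-4H-chromen-2-yl]phenyl acetate F3. Methanolysis (K2CO3, MeOH–THF) gives 5,7-bis(benzyloxy)-2-[4-(benzyloxy)-3-hydroxyphenyl]-4H-chromen-4-one F4. Its single free phenol is sulfated with 2,2,2-trichloroethyl chlorosulfate (Et3N, DMAP, THF) to give 9.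

Step 6 (one-pot global deprotection). The risks are reduction of the C2=C3 bond to the flavanone and incomplete debenzylation under transfer hydrogenation. The fallback avoids hydrogenation altogether. It sets out from 9 and comes back at 10. BCl3 with pentamethylbenzene as cation scavenger (CH2Cl2, −78 °C) removes the three benzyl groups, leaving the acid-stable diester 5-(5,7-dihydroxy-4-oxo-4H-chromen-2-yl)-2-hydroxyphenyl 2,2,2-trichloroethyl sulfate F5. Zn dust with HCO2NH4 in MeOH at 25 °C then cleaves the trichloroethyl group by electron transfer to give 10, which is acidified as in step 6.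

Step 4 (regioselective iodination). The risks are sluggish reaction of the ring deactivated by the sulfate ester and some iodination ortho to the benzyloxy group. The fallback replaces halogenation by para-selective C–H thianthrenation. It sets out from 6 and comes back at 9, bypassing 7. Treatment of 6 with thianthrene S-oxide, (CF3CO)2O and HBF4·OEt2 in MeCN at 0 °C gives 5-[4-(benzyloxy)-3-{[(2,2,2-trichloroethoxy)sulfonyl]oxy}phenyl]-5H-thianthren-5-ium tetrafluoroborate F6. This salt is used as the aryl electrophile toward zinc reagent 8 in the palladium-catalysed coupling of step 5 to give 9.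

**Further compounds**
F1 | step 5 | 2-(benzyloxy)phenyl acetate | CC(=O)Oc1ccccc1OCc1ccccc1
F2 | step 5 | 2-(benzyloxy)-5-iodophenyl acetate | CC(=O)Oc1cc(I)ccc1OCc1ccccc1
F3 | step 5 | 2-(benzyloxy)-5-[5,7-bis(benzyloxy)-4-oxo-4H-chromen-2-yl]phenyl acetate | CC(=O)Oc1cc(-c2cc(=O)c3c(OCc4ccccc4)cc(OCc4ccccc4)cc3o2)ccc1OCc1ccccc1
F4 | step 5 | 5,7-bis(benzyloxy)-2-[4-(benzyloxy)-3-hydroxyphenyl]-4H-chromen-4-one | Oc1cc(-c2cc(=O)c3c(OCc4ccccc4)cc(OCc4ccccc4)cc3o2)ccc1OCc1ccccc1
F5 | step 6 | 5-(5,7-dihydroxy-4-oxo-4H-chromen-2-yl)-2-hydroxyphenyl 2,2,2-trichloroethyl sulfate | Oc1ccc(-c2cc(=O)c3c(O)cc(O)cc3o2)cc1OS(=O)(=O)OCC(Cl)(Cl)Cl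
F6 | step 4 | 5-[4-(benzyloxy)-3-{[(2,2,2-trichloroethoxy)sulfonyl]oxy}phenyl]-5H-thianthren-5-ium tetrafluoroborate | ClC(Cl)(Cl)COS(=O)(=O)Oc1cc([S+]2c3ccccc3Sc3ccccc32)ccc1OCc1ccccc1.F[B-](F)(F)F
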